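C1 is the vanilloyloxy carbinol, then C2, C3=C4(Me), C5–C7, C8(Me)2, C9 (acetoxy carbinol) and C10=C11(Me). The C11–C1 bond completes the 11-membered carbocycle, the only ring that has to be built.
Retrosynthesis: the two ester C–O bonds are cut first, then the ring at C6–C7, then the chain at C1–C11, C8–C9 and C4–C5.
Enabling feature: C5–C6–C7 is a bare trimethylene bridge of the 11-membered ring between alkene carbon C4 and quaternary C8. C6–C7 can therefore be made as a sacrificial C6=C7 alkene from a vinyl group on C8 and an allyl group on C4, and then saturated.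
Forward: fragment C7–C11 and fragment C1–C6 are joined at C1–C11, the ring closes by metathesis, C6=C7 is reduced, and C1 and then C9 are acylated.
Stereochemistry: 9R comes from reagent-controlled reverse prenylation with the (+)-α-pinene-derived borane, and 1S from (R)-oxazaborolidine reduction of the C1 ketone. Z-C10=C11 comes from trans-hydroalumination–iodination and E-C3=C4 from syn-hydrozirconation–iodination; both alkenes are carried on with retention.

Key step: step 11

Assumptions: (−)-Ipc2BH is used as the crystalline reagent made beforehand from (+)-α-pinene and BH3·SMe2 (not counted as a step); the new C6=C7 alkene of the ring-closure product is drawn E, although either geometry serves; cyclopentadienyl ligands are drawn η1 in SMILES.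

Step 1
Reactants: 1 but-2-yn-1-ol
Product: 3 (Z)-3-iodobut-2-en-1-ol, via cyclic alkenylalanate 2 (not isolated)
Conditions: NaAlH2(OCH2CH2OMe)2, THF, 0 °C to rt; then I2, THF, −78 °C to 0 °C
Reagents that add atoms: iodine, [I][I]
Why: Hydroxyl-directed trans-hydroalumination of the propargylic alcohol delivers hydride to the carbinol-side alkyne carbon and ties aluminium to the methyl-bearing carbon in a five-membered alkoxyalanate, and iodinolysis with retention should therefore give only the Z-iodoalkene in which iodine (the site of the later C11–C1 bond) is cis to the future C9.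

Step 2
Reactants: 3 (Z)-3-iodobut-2-en-1-ol
Product: 4 (Z)-3-iodobut-2-enal
Conditions: activated MnO2 (excess), CH2Cl2, rt, dark
Reagents that add atoms: none
Why: Heterogeneous allylic oxidation with neutral MnO2 stops at the enal and, run in the dark with prompt use of the product, should not erode the Z geometry.

Step 3
Reactants: 4 (Z)-3-iodobut-2-enal; 5 3-methylbuta-1,2-diene
Product: 8 (4R,5Z)-6-iodo-3,3-dimethylhepta-1,5-dien-4-ol, via prenylborane 6 (not isolated), via borinate 7 (not isolated)
Conditions: 5, (−)-Ipc2BH, THF, −25 °C; then 4, Et2O, −78 °C; then 3 M NaOH, 30% H2O2, 0 °C to rt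
Reagents that add atoms: none
Why: Hydroboration of the allene at its unsubstituted terminus gives the 3,3-dimethylallylborane, which adds to the enal in a Brown asymmetric allylboration (reverse prenylation) through a closed chair transition state with allyl transposition, forming C8–C9 together with the quaternary C8 and its vinyl group, while the isopinocampheyl ligands derived from (+)-α-pinene steer attack to the Si face of the aldehyde and so set 9R.

Step 4
Reactants: 8 (4R,5Z)-6-iodo-3,3-dimethylhepta-1,5-dien-4-ol
Product: 9 tert-butyl{[(4R,5Z)-6-iodo-3,3-dimethylhepta-1,5-dien-4-yl]oxy}dimethylsilane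
Conditions: TBSOTf, 2,6-lutidine, CH2Cl2, −78 °C to 0 °C
Reagents that add atoms: tert-butyldimethylsilyl triflate, CC(C)(C)[Si](C)(C)OS(=O)(=O)C(F)(F)F
Why: Silylation with the silyl triflate and a hindered pyridine base is the standard way to protect a neopentyl secondary alcohol and leaves the iodoalkene and the vinyl group untouched.

Step 5
Reactants: 10 pent-3-yn-1-ol
Product: 12 (E)-4-iodopent-3-en-1-ol, via alkenylzirconocene 11 (not isolated)
Conditions: Cp2Zr(H)Cl (2.5 equiv), THF, rt to 40 °C; then I2, THF, −78 °C to 0 °C
Reagents that add atoms: iodine, [I][I]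
Why: syn-Hydrozirconation, with one equivalent of hydride spent on the hydroxyl group and the excess equilibrating the regioisomers towards zirconium on the less hindered methyl-bearing carbon, followed by iodinolysis with retention should give the E-iodoalkene that fixes the C3=C4 geometry.

Step 6
Reactants: 12 (E)-4-iodopent-3-en-1-ol; 13 allylboronic acid pinacol ester
Product: 14 (E)-4-methylhepta-3,6-dien-1-ol
Conditions: Pd(PPh3)4 (5 mol %), CsF, THF, reflux
Reagents that add atoms: none
Why: Suzuki–Miyaura coupling of an alkenyl iodide with an allylboronate runs with retention at the sp2 carbon, tolerates the free hydroxyl group and forms C4–C5, giving the skipped diene with its terminal allyl alkene.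

Step 7
Reactants: 14 (E)-4-methylhepta-3,6-dien-1-ol
Product: 15 (E)-4-methylhepta-3,6-dienal
Conditions: Dess–Martin periodinane, pyridine, CH2Cl2, 0 °C; used at once
Reagents that add atoms: none
Why: Dess–Martin oxidation under pyridine buffering is mild and non-basic enough to deliver a β,γ-unsaturated aldehyde without moving C3=C4 into conjugation, provided the aldehyde is used at once.

Step 8
Reactants: 9 tert-butyl{[(4R,5Z)-6-iodo-3,3-dimethylhepta-1,5-dien-4-yl]oxy}dimethylsilane; 15 (E)-4-methylhepta-3,6-dienal
Product: 17 (4E,8Z,10R)-10-[(tert-butyldimethylsilyl)oxy]-4,8,11,11-tetramethyltrideca-1,4,8,12-tetraen-7-ol (both epimers at C7 of the chain, which is ring C1), via alkenylmagnesium chloride 16 (not isolated)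
Conditions: 9, i-PrMgCl·LiCl, THF, 0 °C to rt; then 15, −78 °C to −40 °C; aq NH4Cl at −40 °C
Reagents that add atoms: none
Why: Iodine–magnesium exchange with the LiCl-activated Grignard reagent proceeds with retention of alkene geometry and gives an alkenylmagnesium that is less basic and far less prone to oxygen-to-carbon silyl migration than the lithium analogue, so 1,2-addition to the aldehyde should form C1–C11 with Z-C10=C11 intact, the C1 configuration being irrelevant because step 9 removes it.

Step 9
Reactants: 17 (4E,8Z,10R)-10-[(tert-butyldimethylsilyl)oxy]-4,8,11,11-tetramethyltrideca-1,4,8,12-tetraen-7-ol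
Product: 18 (4E,8Z,10R)-10-[(tert-butyldimethylsilyl)oxy]-4,8,11,11-tetramethyltrideca-1,4,8,12-tetraen-7-one
Conditions: Dess–Martin periodinane, pyridine, CH2Cl2, 0 °C
Reagents that add atoms: none
Why: Buffered Dess–Martin oxidation converges both C1 epimers on one ketone under conditions that should neither conjugate the β,γ-alkene nor isomerise the Z-enone.

Step 10
Reactants: 18 (4E,8Z,10R)-10-[(tert-butyldimethylsilyl)oxy]-4,8,11,11-tetramethyltrideca-1,4,8,12-tetraen-7-one
Product: 19 (4E,7S,8Z,10R)-10-[(tert-butyldimethylsilyl)oxy]-4,8,11,11-tetramethyltrideca-1,4,8,12-tetraen-7-ol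
Conditions: (R)-1-methyl-3,3-diphenyltetrahydro-1H,3H-pyrrolo[1,2-c][1,3,2]oxazaborole (30 mol %), catecholborane, toluene, −78 °C; then MeOH, aq NaHCO3
Reagents that add atoms: none
Why: In this Corey–Bakshi–Shibata reduction the ketone binds to the boron of the (R)-oxazaborolidine with the large trisubstituted alkenyl arm turned away from the catalyst, so hydride reaches the face that gives 1S under reagent control, and catecholborane is the hydride source because at −78 °C it leaves alone the two terminal alkenes that BH3 would hydroborate.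

Step 11
Reactants: 19 (4E,7S,8Z,10R)-10-[(tert-butyldimethylsilyl)oxy]-4,8,11,11-tetramethyltrideca-1,4,8,12-tetraen-7-ol
Product: 20 (1S,2Z,4R,6E,9E)-4-[(tert-butyldimethylsilyl)oxy]-2,5,5,9-tetramethylcycloundeca-2,6,9-trien-1-ol
Conditions: second-generation Grubbs catalyst (H2IMes)(PCy3)Cl2Ru=CHPh (10 mol %, in two portions), 1,4-benzoquinone (20 mol %), toluene (1 mM), 80 °C, argon sparge
Reagents that add atoms: none
Why: The propagating ruthenium methylidene that arises from the benzylidene exchanges with the unhindered allyl terminus, releasing ethene and giving the C6 alkylidene, which adds to the neopentyl vinyl group on C8 by [2+2] cycloaddition; cycloreversion of the ruthenacyclobutane leaves the C6=C7 alkene and returns the methylidene. The reaction type is macrocyclic ring-closing olefin metathesis of an α,ω-diene, which is known for 11-membered carbocycles although these lie at its demanding limit. The single ring closes head-to-head between the two terminal CH= carbons, so both C6 and C7 become members of the 11-membered ring, and the C8(Me)2–CH=CH–CH2–C(Me)=CH array so formed is the one present in the humulene ring, which argues that the E-alkene can be accommodated. No stereocentre is formed, the C1 hydroxyl (tolerated free by the ruthenium carbene and remote from both termini) and the C9 silyl ether are spectators, and the C6=C7 geometry is without consequence because step 12 removes it. The step needs site selectivity for the two monosubstituted alkenes over trisubstituted C3=C4 and C10=C11 and ring closure over oligomerisation: the first rests on the lower substitution of the termini, on the shielding of C10=C11 by its methyl group and the two flanking carbinol carbons, and on the fact that attack of the C6 alkylidene on C10=C11 would demand a seven-membered ring holding an E-alkene, while the second rests on millimolar dilution, the turn imposed by Z-C10=C11 and the gem-dimethyl group at C8. Short reaction time, the ethene purge and 1,4-benzoquinone are meant to hold back migration within the skipped diene and back-biting of a C7 alkylidene on C3=C4, which would contract the ring to a cycloocta-1,5-diene.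

Step 12
Reactants: 20 (1S,2Z,4R,6E,9E)-4-[(tert-butyldimethylsilyl)oxy]-2,5,5,9-tetramethylcycloundeca-2,6,9-trien-1-ol
Product: 21 (1S,2Z,4R,9E)-4-[(tert-butyldimethylsilyl)oxy]-2,5,5,9-tetramethylcycloundeca-2,9-dien-1-ol
Conditions: 2,4,6-triisopropylbenzenesulfonyl hydrazide, Et3N, ClCH2CH2Cl, 50 °C
Reagents that add atoms: none
Why: Diimide, released by base-induced fragmentation of the sulfonyl hydrazide, transfers H2 in a concerted syn fashion at a rate that falls steeply with alkene substitution, so the only disubstituted alkene C6=C7 should be saturated while trisubstituted C3=C4 and C10=C11, the silyl ether and the hydroxyl group persist, as is known for macrocycles made by ring-closing metathesis.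

Step 13
Reactants: 22 vanillic acid
Product: 23 4-acetoxy-3-methoxybenzoic acid
Conditions: Ac2O, pyridine, rt; then H2O
Reagents that add atoms: acetic anhydride, CC(=O)OC(C)=O
Why: Acetylation of the phenol masks the only competing nucleophile of the acid, and the aqueous quench hydrolyses any mixed anhydride back to the free carboxylic acid.

Step 14
Reactants: 21 (1S,2Z,4R,9E)-4-[(tert-butyldimethylsilyl)oxy]-2,5,5,9-tetramethylcycloundeca-2,9-dien-1-ol; 23 4-acetoxy-3-methoxybenzoic acid
Product: 24 (1S,2Z,4R,9E)-4-[(tert-butyldimethylsilyl)oxy]-2,5,5,9-tetramethylcycloundeca-2,9-dien-1-yl 4-acetoxy-3-methoxybenzoate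
Conditions: DCC, 4-(dimethylamino)pyridine (20 mol %), CH2Cl2, 0 °C to rt
Reagents that add atoms: none
Why: Steglich esterification activates the acid as its O-acylisourea and acylpyridinium, acylates the secondary allylic hydroxyl without breaking the C1–O bond and therefore keeps 1S.

Step 15
Reactants: 24 (1S,2Z,4R,9E)-4-[(tert-butyldimethylsilyl)oxy]-2,5,5,9-tetramethylcycloundeca-2,9-dien-1-yl 4-acetoxy-3-methoxybenzoate
Product: 25 (1S,2Z,4R,9E)-4-hydroxy-2,5,5,9-tetramethylcycloundeca-2,9-dien-1-yl 4-acetoxy-3-methoxybenzoate
Conditions: HF·pyridine, pyridine, THF, 0 °C to rt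
Reagents that add atoms: none
Why: Fluoride-driven cleavage of the silicon–oxygen bond with pyridine-buffered HF is the usual way to free neopentyl tert-butyldimethylsilyl ethers, is mild enough for the aryl acetate, the allylic benzoate and both alkenes, and its slightly acidic medium disfavours acyl migration from C1 to C9.

Step 16
Reactants: 25 (1S,2Z,4R,9E)-4-hydroxy-2,5,5,9-tetramethylcycloundeca-2,9-dien-1-yl 4-acetoxy-3-methoxybenzoate
Product: 26 (1S,2Z,4R,9E)-4-acetoxy-2,5,5,9-tetramethylcycloundeca-2,9-dien-1-yl 4-acetoxy-3-methoxybenzoate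
Conditions: Ac2O, Et3N, 4-(dimethylamino)pyridine (20 mol %), CH2Cl2, rt
Reagents that add atoms: acetic anhydride, CC(=O)OC(C)=O
Why: Nucleophilic catalysis by 4-(dimethylamino)pyridine lets acetic anhydride acylate even the hindered neopentyl allylic hydroxyl, with retention at C9 because only the O–H bond reacts.

Step 17
Reactants: 26 (1S,2Z,4R,9E)-4-acetoxy-2,5,5,9-tetramethylcycloundeca-2,9-dien-1-yl 4-acetoxy-3-methoxybenzoate
Product: 27 (1S,2Z,4R,9E)-4-acetoxy-2,5,5,9-tetramethylcycloundeca-2,9-dien-1-yl 4-hydroxy-3-methoxybenzoate (CNP0124394.1)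
Conditions: pyrrolidine (2 equiv), CH2Cl2, 0 °C to rt
Reagents that add atoms: none
Why: In this chemoselective aminolysis the aryl acetate, with its phenoxide leaving group, is attacked by pyrrolidine far faster than the hindered secondary alkyl acetate at C9 or the electron-rich benzoate at C1, so only the phenol should be unmasked.

Compound list
1 | but-2-yn-1-ol | CC#CCO | starting material
2 | sodium cyclic alkenylalanate (five-membered Al–O–CH2–CH=C(Me) ring, two 2-methoxyethoxy ligands) | CC1=CCO[Al-]1(OCCOC)OCCOC.[Na+] | intermediate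
3 | (Z)-3-iodobut-2-en-1-ol | C/C(I)=C/CO | intermediate
4 | (Z)-3-iodobut-2-enal | C/C(I)=C/C=O | intermediate
5 | 3-methylbuta-1,2-diene | C=C=C(C)C | starting material
6 | B-(3-methylbut-2-enyl)diisopinocampheylborane, Ipc groups from (+)-α-pinene | CC(C)=CCB([C@@H]1C[C@@H]2C[C@H]([C@H]1C)C2(C)C)[C@@H]1C[C@@H]2C[C@H]([C@H]1C)C2(C)C | intermediate
7 | diisopinocampheylborinate of alcohol 8 | C=CC(C)(C)[C@H](OB([C@@H]1C[C@@H]2C[C@H]([C@H]1C)C2(C)C)[C@@H]1C[C@@H]2C[C@H]([C@H]1C)C2(C)C)/C=C(C)\I | intermediate
8 | (4R,5Z)-6-iodo-3,3-dimethylhepta-1,5-dien-4-ol | C=CC(C)(C)[C@H](O)/C=C(C)\I | intermediate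
9 | tert-butyl{[(4R,5Z)-6-iodo-3,3-dimethylhepta-1,5-dien-4-yl]oxy}dimethylsilane | C=CC(C)(C)[C@H](O[Si](C)(C)C(C)(C)C)/C=C(C)\I | intermediate
10 | pent-3-yn-1-ol | CC#CCCO | starting material
11 | (E)-alkenylzirconocene chloride bearing a zirconocene chloride alkoxide (Zr trans to the CH2CH2O chain) | C/C(=C\CCO[Zr](Cl)(C1C=CC=C1)C1C=CC=C1)[Zr](Cl)(C1C=CC=C1)C1C=CC=C1 | intermediate
12 | (E)-4-iodopent-3-en-1-ol | OCC/C=C(\C)I | intermediate
13 | allylboronic acid pinacol ester | C=CCB1OC(C)(C)C(C)(C)O1 | starting material
14 | (E)-4-methylhepta-3,6-dien-1-ol | OCC/C=C(\C)CC=C | intermediate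
15 | (E)-4-methylhepta-3,6-dienal | O=CC/C=C(\C)CC=C | intermediate
16 | [(4R)-4-[(tert-butyldimethylsilyl)oxy]-5,5-dimethylhepta-2,6-dien-2-yl]magnesium chloride, Mg cis to C9 | C=CC(C)(C)[C@H](O[Si](C)(C)C(C)(C)C)/C=C(C)\[Mg]Cl | intermediate
17 | (4E,8Z,10R)-10-[(tert-butyldimethylsilyl)oxy]-4,8,11,11-tetramethyltrideca-1,4,8,12-tetraen-7-ol, both carbinol epimers | C=CC(C)(C)[C@H](O[Si](C)(C)C(C)(C)C)/C=C(C)\C(O)C/C=C(\C)CC=C | intermediate
18 | (4E,8Z,10R)-10-[(tert-butyldimethylsilyl)oxy]-4,8,11,11-tetramethyltrideca-1,4,8,12-tetraen-7-one | C=CC(C)(C)[C@H](O[Si](C)(C)C(C)(C)C)/C=C(C)\C(=O)C/C=C(\C)CC=C | intermediate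
19 | (4E,7S,8Z,10R)-10-[(tert-butyldimethylsilyl)oxy]-4,8,11,11-tetramethyltrideca-1,4,8,12-tetraen-7-ol (precursor of the key step) | C=CC(C)(C)[C@H](O[Si](C)(C)C(C)(C)C)/C=C(C)\[C@@H](O)C/C=C(\C)CC=C | intermediate
20 | (1S,2Z,4R,6E,9E)-4-[(tert-butyldimethylsilyl)oxy]-2,5,5,9-tetramethylcycloundeca-2,6,9-trien-1-ol (product of the key step) | O[C@H]1C/C=C(\C)C/C=C/C(C)(C)[C@H](O[Si](C)(C)C(C)(C)C)/C=C\1C | intermediate
21 | (1S,2Z,4R,9E)-4-[(tert-butyldimethylsilyl)oxy]-2,5,5,9-tetramethylcycloundeca-2,9-dien-1-ol | O[C@H]1C/C=C(\C)CCCC(C)(C)[C@H](O[Si](C)(C)C(C)(C)C)/C=C\1C | intermediate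
22 | vanillic acid | COc1cc(C(=O)O)ccc1O | starting material
23 | 4-acetoxy-3-methoxybenzoic acid | COc1cc(C(=O)O)ccc1OC(C)=O | intermediate
24 | (1S,2Z,4R,9E)-4-[(tert-butyldimethylsilyl)oxy]-2,5,5,9-tetramethylcycloundeca-2,9-dien-1-yl 4-acetoxy-3-methoxybenzoate | COc1cc(C(=O)O[C@H]2C/C=C(\C)CCCC(C)(C)[C@H](O[Si](C)(C)C(C)(C)C)/C=C\2C)ccc1OC(C)=O | intermediate
25 | (1S,2Z,4R,9E)-4-hydroxy-2,5,5,9-tetramethylcycloundeca-2,9-dien-1-yl 4-acetoxy-3-methoxybenzoate | COc1cc(C(=O)O[C@H]2C/C=C(\C)CCCC(C)(C)[C@H](O)/C=C\2C)ccc1OC(C)=O | intermediate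
26 | (1S,2Z,4R,9E)-4-acetoxy-2,5,5,9-tetramethylcycloundeca-2,9-dien-1-yl 4-acetoxy-3-methoxybenzoate | COc1cc(C(=O)O[C@H]2C/C=C(\C)CCCC(C)(C)[C@H](OC(C)=O)/C=C\2C)ccc1OC(C)=O | intermediate
27 | (1S,2Z,4R,9E)-4-acetoxy-2,5,5,9-tetramethylcycloundeca-2,9-dien-1-yl 4-hydroxy-3-methoxybenzoate | COc1cc(C(=O)O[C@H]2C/C=C(\C)CCCC(C)(C)[C@H](OC(C)=O)/C=C\2C)ccc1O | target

Total step count: 17. Longest linear sequence: 13 steps (1–4, 8–12, 14–17).

Steps most likely to fail

1. Step 11. Three processes could defeat the ring closure:
- oligomerisation through the reactive allyl terminus may outrun closure onto the shielded neopentyl vinyl group;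
- prolonged heating may bring ring contraction by back-biting on C3=C4;
- prolonged heating may also cause double-bond migration within the skipped diene.

The fallback makes C6–C7 between the fragments and closes the ring at C1–C11 instead. It sets out from 9 and 14 and comes back at 21.
- Cross-metathesis of 9 with an excess of 14, using (H2IMes)(PCy3)Cl2Ru=CHPh at ordinary concentration in CH2Cl2 at reflux, should give the E-configured iodo trienol F1. No intramolecular side reaction is open to it.
- Diimide, generated as in step 12, saturates its only disubstituted alkene in a strain-free open chain to give the iodo dienol F2.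
- Buffered Dess–Martin oxidation gives the iodo aldehyde F3.
- An intramolecular Nozaki–Hiyama–Kishi reaction (CrCl2 in excess, NiCl2 1 mol %, DMSO–THF, high dilution) closes the 11-membered ring to the macrocyclic allylic alcohol F4 as its C1 epimers.
- Dess–Martin oxidation leads to the macrocyclic enone F5.
- Reduction with catecholborane and the (R)-oxazaborolidine of step 10 delivers 21.

2. Step 12. Site selectivity may be lost. Strain could speed up reduction of the ring E-C3=C4 alkene, while the neopentyl position slows attack at C6=C7, so over-reduction sets in before conversion is complete. The fallback sets out from 20 and comes back at 21. The concerted hydrogen transfer is replaced by homogeneous hydrogenation with RhCl(PPh3)3 under 1 atm H2 in benzene–ethanol. Here the alkene must coordinate to rhodium before insertion, which trisubstituted alkenes do very poorly, so discrimination comes from binding and not from a rate ratio of a bimolecular pericyclic step. No new compound is made (entry F0).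

3. Step 8. The iodine–magnesium exchange may be slow at the hindered iodoalkene. The basic Grignard reagent may enolise or conjugate the β,γ-unsaturated aldehyde. The magnesium alkoxide may trigger silyl migration from the C9 oxygen to the C1 oxygen. The fallback sets out from 9 and 15 and comes back at 17 through an intermolecular Nozaki–Hiyama–Kishi coupling (CrCl2 in excess, NiCl2 1 mol %, DMF, rt). Zerovalent nickel inserts into the carbon–iodine bond with retention, and transfer to trivalent chromium gives a weakly basic alkenylchromium that adds to aldehydes without deprotonating them. The resulting chromium alkoxide is a poor trigger for silyl transfer. No new compound is made (entry F0).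

Further compounds
F1 | step 11 | (3E,6E,9R,10Z)-9-[(tert-butyldimethylsilyl)oxy]-11-iodo-4,8,8-trimethyldodeca-3,6,10-trien-1-ol | OCC/C=C(\C)C/C=C/C(C)(C)[C@H](O[Si](C)(C)C(C)(C)C)/C=C(C)\I
F2 | step 11 | (3E,9R,10Z)-9-[(tert-butyldimethylsilyl)oxy]-11-iodo-4,8,8-trimethyldodeca-3,10-dien-1-ol | OCC/C=C(\C)CCCC(C)(C)[C@H](O[Si](C)(C)C(C)(C)C)/C=C(C)\I
F3 | step 11 | (3E,9R,10Z)-9-[(tert-butyldimethylsilyl)oxy]-11-iodo-4,8,8-trimethyldodeca-3,10-dienal | O=CC/C=C(\C)CCCC(C)(C)[C@H](O[Si](C)(C)C(C)(C)C)/C=C(C)\I
F4 | step 11 | (2Z,4R,9E)-4-[(tert-butyldimethylsilyl)oxy]-2,5,5,9-tetramethylcycloundeca-2,9-dien-1-ol, both C1 epimers | OC1C/C=C(\C)CCCC(C)(C)[C@H](O[Si](C)(C)C(C)(C)C)/C=C\1C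
F5 | step 11 | (2Z,4R,9E)-4-[(tert-butyldimethylsilyl)oxy]-2,5,5,9-tetramethylcycloundeca-2,9-dien-1-one | O=C1C/C=C(\C)CCCC(C)(C)[C@H](O[Si](C)(C)C(C)(C)C)/C=C\1C
F0 | step 12 | none | none
F0 | step 8 | none | none
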